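**Assumption:** enantiopure (S)-tetrahydrofurfuryl alcohol is commercially available. If not, it is made in one step by BH3 reduction of commercial (S)-tetrahydro-2-furoic acid.

## Retrosynthetic overview
- The target is a 2,5-trans-THF (2R,5S) carrying a CO2Me-propyl chain at C2 and an (E)-enyne–(E)-vinyl bromide chain at C5.
- The enyne C(sp)–C(sp2) bond is disconnected by Sonogashira coupling, giving terminal alkyne **7** and the (E,E)-dibromodiene **10**. Compound **10** comes from 1,6-dibromohexane via 1,9-decadiyne.
- Key radical disconnection: the C5–C(sp) bond. A HAT-generated α-oxy radical at C5 of THF **4** is alkynylated by TIPS-EBX anti to the C2 chain, which sets the trans relationship.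
- THF **4** comes from chiral-pool (S)-THF-methanol by iodination and Giese addition to methyl acrylate. The THF ring is already present in the starting material, so no ring-forming step is needed and C2 is never touched.

## Route

**Step 1**
Reactants: **1**, (S)-(tetrahydrofuran-2-yl)methanol
Product: **2**, (S)-2-(iodomethyl)tetrahydrofuran
Conditions: PPh3, I2, imidazole, CH2Cl2, 0 °C → rt
Reagents that add atoms: iodine, II
Why: Appel-type iodination at the primary carbinol carbon, so the C2 stereocentre is untouched.

**Step 2**
Reactants: **2**; **3**, methyl acrylate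
Product: **4**, methyl (R)-4-(tetrahydrofuran-2-yl)butanoate
Conditions: methyl acrylate (5 equiv), (TMS)3SiH (1.2 equiv, slow addition), Et3B (0.1 equiv)/air, toluene, rt
Reagents that add atoms: none
Why: Giese radical conjugate addition. The primary radical CH2• adds to the acrylate and the resulting α-ester radical is reduced by the silane. This installs the (CH2)3CO2Me chain (CH2 from the iodide plus CH2CH2CO2Me from the acrylate), and C2 is not involved.

**Step 3**
Reactants: **4** (2.5 equiv); **5**, TIPS-EBX (1-[(triisopropylsilyl)ethynyl]-1,2-benziodoxol-3(1H)-one)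
Product: **6**, methyl 4-[(2R,5S)-5-(TIPS-ethynyl)tetrahydrofuran-2-yl]butanoate
Conditions: TBADT (2 mol%), MeCN, 390 nm LEDs, rt, N2
Reagents that add atoms: TIPS-EBX, CC(C)[Si](C#CI1OC(=O)c2ccccc12)(C(C)C)C(C)C
Why: Proposed new method: this applies known decatungstate-photocatalysed C(sp3)–H alkynylation of ethers (excited W10O32⁴⁻ abstracts the hydridic α-oxy H; the radical adds to EBX and loses the iodanyl group) to a 2-alkyl-THF, with diastereocontrol. The less hindered, more hydridic C5–H is abstracted in preference to the tertiary C2–H. The bulky TIPS-EBX then traps the C5 radical on the face anti to the C2 chain, giving 2,5-trans. The closest known reaction type is Giese-type radical trapping of 2-substituted THF radicals, which is anti-selective. Any cis isomer is removed after step 4.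

**Step 4**
Reactants: **6**
Product: **7**, methyl 4-[(2R,5S)-5-ethynyltetrahydrofuran-2-yl]butanoate
Conditions: TBAF, AcOH (buffer), THF, 0 °C; chromatographic separation of the trans isomer
Reagents that add atoms: none
Why: Fluoride desilylation of the TIPS-alkyne. Buffering prevents ester attack and propargylic epimerisation, and no stereocentre is altered.

**Step 5**
Reactants: **8**, 1,6-dibromohexane
Product: **9**, deca-1,9-diyne
Conditions: LiC≡CH·ethylenediamine (3 equiv), DMSO, rt
Reagents that add atoms: lithium acetylide–ethylenediamine complex, [Li+].[C-]#C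
Why: Double SN2 alkylation of acetylide on the primary dibromide, giving the C2 + (CH2)6 + C2 skeleton.

**Step 6**
Reactants: **9**
Product: **10**, (1E,9E)-1,10-dibromodeca-1,9-diene
Conditions: Cp2Zr(H)Cl (2.4 equiv), THF, rt, then NBS (2.4 equiv), 0 °C → rt
Reagents that add atoms: N-bromosuccinimide, O=C1CCC(=O)N1Br
Why: Hydrozirconation is syn and anti-Markovnikov, giving (E)-alkenylzirconocenes at both terminal alkynes. Bromodezirconation with NBS occurs with retention, giving the (E)-vinyl bromides.

**Step 7**
Reactants: **7** (1 equiv); **10** (5 equiv)
Product: **11**, Mutafuran C, methyl 4-[(2R,5S)-5-((3E,11E)-12-bromododeca-3,11-dien-1-yn-1-yl)tetrahydrofuran-2-yl]butanoate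
Conditions: Pd(PPh3)4 (5 mol%), CuI (10 mol%), iPr2NH, THF, 40 °C, degassed
Reagents that add atoms: none
Why: Sonogashira coupling with retention of alkene geometry. The large excess of symmetric dibromide statistically favours mono-coupling, leaves one (E)-vinyl bromide intact, and the excess is recoverable.

## Checks
- The target is a 2,5-trans-THF (2R,5S) with the (CH2)3CO2Me chain and the C≡C–CH=CH–(CH2)6–CH=CH–Br chain.
- Carbon count: compound **7** has 11 C and **10** has 10 C, giving 21 C in **11**, as in the target SMILES.
- C2 comes from the chiral pool and is untouched through steps 1, 2, 4 and 7; a small risk of C2 erosion in step 3 is noted below.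
- C5 is set in step 3 and is not exposed to strong base afterwards.
- The ester, THF ring and vinyl bromides survive steps 4 and 7. In step 7, oxidative addition is slower for the vinyl bromides than for the vinyl iodides normally used, but 40 °C with CuI is sufficient.

## Compound list
1 | (S)-(tetrahydrofuran-2-yl)methanol | OC[C@@H]1CCCO1 | starting material
2 | (S)-2-(iodomethyl)tetrahydrofuran | IC[C@@H]1CCCO1 | intermediate
3 | methyl acrylate | C=CC(=O)OC | starting material
4 | methyl (R)-4-(tetrahydrofuran-2-yl)butanoate | COC(=O)CCC[C@@H]1CCCO1 | intermediate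
5 | TIPS-EBX | CC(C)[Si](C#CI1OC(=O)c2ccccc12)(C(C)C)C(C)C | reagent (alkynyl donor)
6 | methyl 4-[(2R,5S)-5-(TIPS-ethynyl)THF-2-yl]butanoate | COC(=O)CCC[C@@H]1CC[C@@H](C#C[Si](C(C)C)(C(C)C)C(C)C)O1 | intermediate
7 | methyl 4-[(2R,5S)-5-ethynylTHF-2-yl]butanoate | COC(=O)CCC[C@@H]1CC[C@@H](C#C)O1 | intermediate
8 | 1,6-dibromohexane | BrCCCCCCBr | starting material
9 | deca-1,9-diyne | C#CCCCCCCC#C | intermediate
10 | (1E,9E)-1,10-dibromodeca-1,9-diene | Br/C=C/CCCCCC/C=C/Br | intermediate
11 | Mutafuran C | COC(=O)CCC[C@@H]1CC[C@@H](C#C/C=C/CCCCCC/C=C/Br)O1 | target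

**Total steps:** 7. **Longest linear sequence:** 5 (steps 1, 2, 3, 4, 7).

## Three steps most likely to fail
1. **Step 3 (C–H alkynylation).** The trans:cis ratio may be modest, C2–H abstraction could erode C2, and chain CH2 positions could compete. Fallback: form the ring by Co-catalysed Mukaiyama-type oxidative cyclisation of the appropriate enantiomer of methyl 5-hydroxynon-8-enoate, which gives the trans-5-(hydroxymethyl)THF. Then oxidise to the aldehyde and convert to alkyne **7** with Ohira–Bestmann reagent.
2. **Step 7 (mono-Sonogashira on a dibromide).** Bis-coupling or sluggish vinyl bromide coupling may occur. Fallback: couple **7** with (E)-I–CH=CH–(CH2)6–C≡C–TMS, remove TMS with K2CO3/MeOH, then install the terminal (E)-vinyl bromide by Cp2Zr(H)Cl/NBS.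
3. **Step 6 (double hydrozirconation/bromination).** Partial conversion or E/Z leakage would give a mixture of products. Fallback: ozonolyse cyclooctene (Me2S work-up) to octanedial, then apply a Takai-type CrCl2/CHBr3 olefination to give the (E)-dibromide.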